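The data come from a simulation from invented constants, noise included.

Slowness sits in the making of product: in both earlier runs substrate drops quickly, while product climbs steadily from 1.00 min to 2.50 min, so that stretch is the one to read.

| setting | birch | cedar | flask |
|---|---|---|---|
| substrate | 10 mM | 40 mM | 20 mM |
| reagent | 22 mM | 22 mM | 22.0 mM |
| precatalyst | 0.50 mM | 0.50 mM | 0.50 mM |
| remark | run made earlier | run made earlier |  |

| run | time / min | product / % | substrate / % |
|---|---|---|---|
| birch | 0.500 | 2.7 | 45.5 |
| birch | 1.00 | 10.6 | 26.8 |
| birch | 1.33 | 16.4 | 24.9 |
| birch | 2.00 | 24.6 | 20.1 |
| birch | 2.50 | 30.4 | 18.9 |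
| cedar | 0.500 | 1.0 | 44.2 |
| cedar | 1.00 | 10.3 | 26.4 |
| cedar | 1.33 | 15.1 | 23.9 |
| cedar | 2.00 | 23.7 | 22.2 |
| cedar | 2.50 | 27.4 | 20.4 |

(readings scatter by 1 percentage point)

- no earlier run changes the charge of reagent; that part of a forecast is a guess
- no earlier run changes the charge of precatalyst; that part of a forecast is a guess

1. factor on the rate of making product when 20% of the substrate are converted if reagent is charged twice over
2. factor on the rate when 20% of the substrate are converted if precatalyst is charged at 0.050 mM instead

Column against column, the birch run makes 0.132 min⁻¹ of its substrate charge into product over that stretch, and the cedar run makes 0.114 min⁻¹ of its own, which is slower by a ratio of 0.864. The two curves stay close in fractions of the charge although the substrate charges differ by a factor of 4.00, so this reckoning treats substrate as cancelling and puts the gap on reagent.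

If each product costs one reagent, the birch run holds on average 0.907 of its reagent there, and the cedar run holds 0.657, which is less than the birch run holds. The decade slope (the reaction order) is the log10 of the rate ratio over the log10 of the reagent ratio: 0.456.

It rests on a gap of 2.7 percentage points built from four readings, each scattering by 1 point, so it is weak. This reckoning commits to 1.37 for doubled reagent. For precatalyst, a guessed slope of one gives 0.100.

The forecast says 1.3 and 0.12: “That lies between zero and first order in reagent, so order is roughly 0.4, which is weakly determined.”

The flask gives 1.98 and 0.221. Read the same way, the decade slope is 0.986 for reagent, where the runs read 0.456, and 0.655 for precatalyst at 0.050 mM.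

    substrate + free catalyst ⇌ free catalyst + intermediate (K = 2.60, k = 329 M⁻¹ s⁻¹)
    reagent + free catalyst + intermediate → free catalyst + product (k = 991 M⁻² s⁻¹)
    free catalyst → spent catalyst (k = 0.0107 s⁻¹)
    precatalyst → free catalyst (k = 0.0194 s⁻¹)

In the flask, 20% conversion comes at 0.215 min, sooner than the half-life of precatalyst, 0.60 min as it stands at 0.362 min, and 77.8% of the catalyst is then still precatalyst. With 0.050 mM charged, the same conversion finds 45.6% of the catalyst free.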